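Count the catalyst lifetimes that fit into the time the flask needs to reach the asked conversion.

left-handed substrate 0.016 M; partner 0.0192 M; free catalyst 0.16 mM; right-handed substrate 0.016 M

    partner + free catalyst + left-handed substrate → free catalyst + left-handed product (k1 = 9200 L² mol⁻² s⁻¹)
    partner + free catalyst + right-handed substrate → free catalyst + right-handed product (k2 = 1800 L² mol⁻² s⁻¹)
    free catalyst → spent catalyst B (k3 = 0.014 s⁻¹)
    partner + free catalyst → spent catalyst A (k4 = 0.21 L mol⁻¹ s⁻¹)

- free catalyst is single-handed; left-handed substrate and right-handed substrate are mirror images of each other, charged as a racemate, each of them at the stated concentration
- charge of left-handed substrate (flask): 0.016 M

1. the form that holds most of the catalyst when 5.0% of the left-handed substrate and right-handed substrate together are converted (spent catalyst A / free catalyst / spent catalyst B)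
2. its share of the catalyst then
3. factor on the rate of making left-handed product when 5.0% of the left-handed substrate and right-handed substrate together are converted if partner is charged twice over
4. factor on the rate when 5.0% of the left-handed substrate and right-handed substrate together are converted if free catalyst is charged at 1.5 mM instead

Free catalyst died by two routes, each first order in it, and with partner as charged I took the pseudo-first-order loss constant λ as the decay constant plus the partner-route constant times partner, 1.08 min⁻¹, which gave a lifetime τ = 1/λ of 0.924 min. The mark was a turnover x of 1.60 mM, and I defined n as the time to the mark divided by τ.

Two extreme flasks could be solved in the head. With reagents held as charged and the catalyst undying, the mark took 0.0493 min, or 0.0534 lifetimes. With partner and both substrates held from the first moment at their charges minus x, and the catalyst again undying, it took 0.0598 min, or 0.0647 lifetimes. The reagents fell gradually from the first state, and at the mark they stood no lower than the second, because x counts both substrates together; so, with the catalyst loss set aside, I placed the real flask between the two, the second time being longer than the first, and took their mean, 0.0590.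

Since n lay far below one, I expected free catalyst to hold most of the catalyst, with a share exp(−n) of 94.3%. For the flask with partner charged twice over, I took the time as half of its value and raised λ for the added partner, and the partner left and the catalyst surviving together gave a factor of 2.14. For the flask with the larger catalyst charge, I shortened the time by the ratio of charges, which gave 9.88.

The forecast gave free catalyst at 94.3%, with factors 2.14 and 9.9, on the ground that “the catalyst dies over about a minute”.

The flask reached the mark at 0.0551 min against a lifetime τ of 0.924 min, which is 0.0596 lifetimes, and it then held free catalyst at 94.3%, beside 4.49% spent catalyst B and 1.24% spent catalyst A, while the factors came out at 2.14 and 9.88. In the flask charged with 1.5 mM of free catalyst, the count scaled by the ratio of charges is 0.00636 lifetimes, and that flask held 99.4% of its catalyst as free catalyst at the same conversion.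

The constants used here belong to no real substance; the rest is arithmetic.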